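**Retrosynthetic overview**

1. Oxolane numbering used here: O1, C2 (aryl), C3 (CH2OH), C4 (aroyl), C5 (CH2). The end game is hydrogenolysis of two phenolic benzyl ethers; the C3 CH2OH comes from a C3 vinyl group by oxidative cleavage and aldehyde-selective reduction.
2. Key disconnection: O1–C5 and C3–C4 are made together in a palladium-catalysed (3+2) cycloaddition. The trans-(2R,3R)-2-aryl-3-vinyloxirane supplies O1–C2–C3 as a π-allylpalladium alkoxide zwitterion; an aryl vinyl ketone supplies C4=C5.
3. Enabling feature: in the oxolane ring, O1 lies β to the C4 aryl ketone carbonyl (C5 is the β-carbon, C4 the α-carbon), an oxa-Michael/enolate relationship. C3, next to the benzylic C2–O1 bond, carries a one-carbon branch that can be grown to a vinyl group, which makes C3 an allyl terminus. The extra vinyl CH2 is a temporary activating group, removed in step 7.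
4. Both partners come from O-benzylsyringaldehyde: allylphosphonate olefination then Shi epoxidation (sets C2 and, through the trans-epoxide, C3); vinyl Grignard addition then MnO2 oxidation.
5. Ring order: both benzene rings are bought; a transient oxirane (step 3) is expanded into the oxolane, the only ring built, in step 6.

Key step: step 6

Remark (assumption): the two palladium-bound intermediates of step 6 are drawn as σ-allyl forms with the dppe ligand left out.

**Route**

Step 1
Reactants: 1 syringaldehyde (4-hydroxy-3,5-dimethoxybenzaldehyde)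
Product: 2 4-(benzyloxy)-3,5-dimethoxybenzaldehyde
Conditions: BnBr, K2CO3, DMF, 60 °C
Reagents that add atoms: benzyl bromide, BrCc1ccccc1
Why: Williamson ether synthesis on the phenoxide, which masks the acidic phenol through the basic and organometallic steps and is removable by hydrogenolysis at the end.

Step 2
Reactants: 2 4-(benzyloxy)-3,5-dimethoxybenzaldehyde
Product: 3 (E)-1-[4-(benzyloxy)-3,5-dimethoxyphenyl]buta-1,3-diene
Conditions: diethyl allylphosphonate, n-BuLi, THF, −78 °C; then 2 and HMPA, −78 °C to rt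
Reagents that add atoms: diethyl allylphosphonate, C=CCP(=O)(OCC)OCC
Why: Horner–Wadsworth–Emmons olefination with the α-lithiated allylphosphonate, which with aromatic aldehydes should give the terminal (E)-1,3-diene through the thermodynamically preferred elimination.

Step 3
Reactants: 3 (E)-1-[4-(benzyloxy)-3,5-dimethoxyphenyl]buta-1,3-diene
Product: 4 (2R,3R)-2-[4-(benzyloxy)-3,5-dimethoxyphenyl]-3-ethenyloxirane (trans)
Conditions: Shi ketone from D-fructose (1,2:4,5-di-O-isopropylidene-β-D-erythro-2,3-hexodiulo-2,6-pyranose, 30 mol %), Oxone (2KHSO5·KHSO4·K2SO4), K2CO3, n-Bu4NHSO4 (cat.), MeCN/dimethoxymethane/aq. Na2B4O7 buffer (pH 10.5), 0 °C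
Reagents that add atoms: potassium peroxymonosulfate (active component of Oxone), [K+].[O-]S(=O)(=O)OO
Why: Shi asymmetric epoxidation, in which the chiral dioxirane formed in situ should epoxidise only the electron-rich trans-disubstituted styrenyl double bond (the terminal vinyl group is a poor substrate for this catalyst) through a spiro transition state that, as with other trans-β-substituted styrenes, delivers the (R,R)-epoxide and so fixes C2 and the trans geometry used in step 6.

Step 4
Reactants: 2 4-(benzyloxy)-3,5-dimethoxybenzaldehyde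
Product: 5 1-[4-(benzyloxy)-3,5-dimethoxyphenyl]prop-2-en-1-ol (racemic)
Conditions: CH2=CHMgBr, THF, −78 to 0 °C; then aq. NH4Cl
Reagents that add atoms: vinylmagnesium bromide, C=C[Mg]Br
Why: Grignard 1,2-addition to the aldehyde, whose new stereocentre needs no control because it is oxidised away in step 5.

Step 5
Reactants: 5 1-[4-(benzyloxy)-3,5-dimethoxyphenyl]prop-2-en-1-ol
Product: 6 1-[4-(benzyloxy)-3,5-dimethoxyphenyl]prop-2-en-1-one
Conditions: activated MnO2 (excess), CH2Cl2, rt; filtered and used at once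
Reagents that add atoms: none
Why: MnO2 oxidation of a doubly activated (benzylic and allylic) alcohol under neutral heterogeneous conditions, whose filtration-only work-up suits the polymerisation-prone aryl vinyl ketone.

Step 6
Reactants: 4 (2R,3R)-2-[4-(benzyloxy)-3,5-dimethoxyphenyl]-3-ethenyloxirane; 6 1-[4-(benzyloxy)-3,5-dimethoxyphenyl]prop-2-en-1-one
Product: 9 [(3S,4S,5S)-5-[4-(benzyloxy)-3,5-dimethoxyphenyl]-4-ethenyloxolan-3-yl][4-(benzyloxy)-3,5-dimethoxyphenyl]methanone (all-trans), via π-allylpalladium alkoxide zwitterion 7 (not isolated), via π-allylpalladium enolate 8 (not isolated)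
Conditions: Pd2(dba)3·CHCl3 (2.5 mol %), dppe (5.5 mol %), 6 (1.5 equiv), THF, 0 °C to rt, slow addition of 4
Reagents that add atoms: none
Why: Zerovalent palladium ionises the allylic C3–O bond of 4 with inversion to give the zwitterionic π-allylpalladium alkoxide 7, whose benzylic alkoxide adds to the unsubstituted β-carbon of enone 6 (oxa-Michael, O1–C5) to give enolate 8, and the enolate carbon then attacks the proximal allyl terminus (C3–C4) and releases the catalyst. The closest known reaction type is the palladium-catalysed formal (3+2) cycloaddition of vinyl epoxides (and of vinyl aziridines and vinylethylene carbonates) with Michael acceptors, α,β-unsaturated ketones included, which gives 3-vinyltetrahydrofurans. The oxolane ring closes by 5-exo-trig attack of the enolate α-carbon on the π-allyl unit, the vinyl group staying exocyclic, in preference to seven-membered closure at the distal terminus or through the enolate oxygen. C2 is carried over unchanged from the epoxide; C3 is set by attack anti to palladium, so that two inversions give net retention and place vinyl trans to the C2 aryl group, the same outcome that the less crowded transition state would give if the allyl faces interconvert; C4 is set with the aroyl group trans to vinyl in the envelope transition state and, being α to the ketone, can settle to the same all-trans isomer under the weakly basic conditions. The step needs chemoselective capture of 7 by the enone before hydride-shift isomerisation of the zwitterion or oligomerisation of the enone, which the very electrophilic and sterically open terminal vinyl ketone, held in excess while 4 is added slowly, should secure.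

Step 7
Reactants: 9 [(3S,4S,5S)-5-[4-(benzyloxy)-3,5-dimethoxyphenyl]-4-ethenyloxolan-3-yl][4-(benzyloxy)-3,5-dimethoxyphenyl]methanone
Product: 11 (2S,3S,4S)-2-[4-(benzyloxy)-3,5-dimethoxyphenyl]-4-[4-(benzyloxy)-3,5-dimethoxybenzoyl]oxolane-3-carbaldehyde, via vicinal diol 10 (not isolated)
Conditions: OsO4 (2 mol %), NaIO4 (4 equiv), 2,6-lutidine, dioxane/H2O (3:1), rt
Reagents that add atoms: osmium tetroxide (catalyst, oxygen transfer), O=[Os](=O)(=O)=O; sodium periodate (terminal oxidant, source of the new oxygen), [Na+].[O-]I(=O)(=O)=O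
Why: Lemieux–Johnson oxidation, in which OsO4 dihydroxylates the only alkene to diol 10 and periodate cleaves it in the same flask, the 2,6-lutidine buffer keeping the medium near neutral so that C3 and C4, already in the more stable all-trans arrangement, should not be eroded.

Step 8
Reactants: 11 (2S,3S,4S)-2-[4-(benzyloxy)-3,5-dimethoxyphenyl]-4-[4-(benzyloxy)-3,5-dimethoxybenzoyl]oxolane-3-carbaldehyde
Product: 12 [(3S,4R,5S)-5-[4-(benzyloxy)-3,5-dimethoxyphenyl]-4-(hydroxymethyl)oxolan-3-yl][4-(benzyloxy)-3,5-dimethoxyphenyl]methanone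
Conditions: NaBH4 (1 equiv), CH2Cl2/EtOH (7:3), −78 °C; then H2O
Reagents that add atoms: none
Why: Chemoselective borohydride reduction, in which the aliphatic aldehyde should react far faster at −78 °C than the conjugated, electron-rich aryl ketone, with no new stereocentre formed and C3 and C4 untouched under the cold, brief conditions.

Step 9
Reactants: 12 [(3S,4R,5S)-5-[4-(benzyloxy)-3,5-dimethoxyphenyl]-4-(hydroxymethyl)oxolan-3-yl][4-(benzyloxy)-3,5-dimethoxyphenyl]methanone
Product: 13 [(3S,4R,5S)-5-(4-hydroxy-3,5-dimethoxyphenyl)-4-(hydroxymethyl)oxolan-3-yl](4-hydroxy-3,5-dimethoxyphenyl)methanone (target)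
Conditions: H2 (1 atm), Pd/C (10% Pd on carbon), EtOAc, rt
Reagents that add atoms: none
Why: Catalytic hydrogenolysis of the two aryl benzyl ethers, which in neutral ethyl acetate at 1 atm should be much faster than reduction of the electron-rich aryl ketone or cleavage of the benzylic C2–O1 ring bond, and which touches no stereocentre.

**Compound list**

1 | syringaldehyde (4-hydroxy-3,5-dimethoxybenzaldehyde) | COc1cc(C=O)cc(OC)c1O | starting material
2 | 4-(benzyloxy)-3,5-dimethoxybenzaldehyde | COc1cc(C=O)cc(OC)c1OCc1ccccc1 | intermediate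
3 | (E)-1-[4-(benzyloxy)-3,5-dimethoxyphenyl]buta-1,3-diene | C=C/C=C/c1cc(OC)c(OCc2ccccc2)c(OC)c1 | intermediate
4 | (2R,3R)-2-[4-(benzyloxy)-3,5-dimethoxyphenyl]-3-ethenyloxirane | C=C[C@H]1O[C@@H]1c1cc(OC)c(OCc2ccccc2)c(OC)c1 | intermediate
5 | 1-[4-(benzyloxy)-3,5-dimethoxyphenyl]prop-2-en-1-ol (racemic) | C=CC(O)c1cc(OC)c(OCc2ccccc2)c(OC)c1 | intermediate
6 | 1-[4-(benzyloxy)-3,5-dimethoxyphenyl]prop-2-en-1-one | C=CC(=O)c1cc(OC)c(OCc2ccccc2)c(OC)c1 | intermediate
7 | zwitterionic π-allylpalladium alkoxide from 4 (σ-allyl form, dppe omitted; carbinol carbon configured as C2 of 4) | [O-][C@H](c1cc(OC)c(OCc2ccccc2)c(OC)c1)/C=C/C[Pd+] | intermediate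
8 | π-allylpalladium enolate, the oxa-Michael adduct of 7 and 6 (σ-allyl form, dppe omitted) | [O-]C(=CCO[C@H](c1cc(OC)c(OCc2ccccc2)c(OC)c1)/C=C/C[Pd+])c1cc(OC)c(OCc2ccccc2)c(OC)c1 | intermediate
9 | [(3S,4S,5S)-5-[4-(benzyloxy)-3,5-dimethoxyphenyl]-4-ethenyloxolan-3-yl][4-(benzyloxy)-3,5-dimethoxyphenyl]methanone (all-trans) | COc1cc(C(=O)[C@@H]2CO[C@H](c3cc(OC)c(OCc4ccccc4)c(OC)c3)[C@H]2C=C)cc(OC)c1OCc1ccccc1 | intermediate
10 | [(3S,4R,5S)-5-[4-(benzyloxy)-3,5-dimethoxyphenyl]-4-(1,2-dihydroxyethyl)oxolan-3-yl][4-(benzyloxy)-3,5-dimethoxyphenyl]methanone (both carbinol epimers) | COc1cc(C(=O)[C@@H]2CO[C@H](c3cc(OC)c(OCc4ccccc4)c(OC)c3)[C@H]2C(O)CO)cc(OC)c1OCc1ccccc1 | intermediate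
11 | (2S,3S,4S)-2-[4-(benzyloxy)-3,5-dimethoxyphenyl]-4-[4-(benzyloxy)-3,5-dimethoxybenzoyl]oxolane-3-carbaldehyde | COc1cc(C(=O)[C@@H]2CO[C@H](c3cc(OC)c(OCc4ccccc4)c(OC)c3)[C@H]2C=O)cc(OC)c1OCc1ccccc1 | intermediate
12 | [(3S,4R,5S)-5-[4-(benzyloxy)-3,5-dimethoxyphenyl]-4-(hydroxymethyl)oxolan-3-yl][4-(benzyloxy)-3,5-dimethoxyphenyl]methanone | COc1cc(C(=O)[C@@H]2CO[C@H](c3cc(OC)c(OCc4ccccc4)c(OC)c3)[C@H]2CO)cc(OC)c1OCc1ccccc1 | intermediate
13 | [(3S,4R,5S)-5-(4-hydroxy-3,5-dimethoxyphenyl)-4-(hydroxymethyl)oxolan-3-yl](4-hydroxy-3,5-dimethoxyphenyl)methanone | COc1cc(C(=O)[C@@H]2CO[C@H](c3cc(OC)c(O)c(OC)c3)[C@H]2CO)cc(OC)c1O | target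

**Step count**

Total step count: 9
Longest linear sequence: 7 steps (steps 1, 2, 3, 6, 7, 8, 9)

**Three steps most likely to fail**

1. Step 6. The zwitterion may isomerise by hydride shift to an allyl aryl ketone, or collapse, before it meets the enone. The vinyl ketone may oligomerise under the alkoxide and enolate. Trans selectivity at C3 may erode if the allyl faces interconvert and ring closure is not selective. The fallback separates the two bond formations; it sets out from 4 (with 6) and comes back at 9. Pd(PPh3)4-catalysed 1,4-addition of acetic acid to 4 (THF, 0 °C) should give (S,E)-4-[4-(benzyloxy)-3,5-dimethoxyphenyl]-4-hydroxybut-2-en-1-yl acetate F1. PMe3-catalysed oxa-Michael addition of its benzylic hydroxyl to 6 should give the keto ether (S,E)-4-[4-(benzyloxy)-3,5-dimethoxyphenyl]-4-{3-[4-(benzyloxy)-3,5-dimethoxyphenyl]-3-oxopropoxy}but-2-en-1-yl acetate F2, formed without palladium and without a free alkoxide on an allyl cation. Deprotonation with LiN(SiMe3)2 (THF, −78 °C) should give the lithium enolate of F2 F3. Intramolecular Tsuji–Trost allylation of F3 with Pd(PPh3)4 (−78 to 0 °C) should then close the oxolane to 9 under the same stereochemical control (aryl/vinyl trans, aroyl trans to vinyl).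

2. Step 3. Site selectivity between the two diene double bonds may be poor, the diene may be over-oxidised, the electron-rich benzylic epoxide may open solvolytically in the aqueous medium, or facial selectivity may be insufficient. The fallback uses hydroxyl-directed epoxidation; it sets out from 2 and comes back at 4.
   - Horner–Wadsworth–Emmons reaction of 2 with triethyl phosphonoacetate (NaH, THF) should give ethyl (E)-3-[4-(benzyloxy)-3,5-dimethoxyphenyl]prop-2-enoate F4.
   - i-Bu2AlH (CH2Cl2, −78 °C) should reduce F4 through (E)-3-[4-(benzyloxy)-3,5-dimethoxyphenyl]prop-2-enal F5 (not isolated) to (E)-3-[4-(benzyloxy)-3,5-dimethoxyphenyl]prop-2-en-1-ol F6.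
   - Sharpless asymmetric epoxidation (Ti(OiPr)4, D-(−)-diisopropyl tartrate, t-BuOOH, 4 Å sieves, CH2Cl2, −20 °C) should give [(2R,3R)-3-[4-(benzyloxy)-3,5-dimethoxyphenyl]oxiran-2-yl]methanol F7 under anhydrous conditions.
   - Parikh–Doering oxidation (SO3·pyridine, DMSO, i-Pr2NEt) should give (2S,3R)-3-[4-(benzyloxy)-3,5-dimethoxyphenyl]oxirane-2-carbaldehyde F8.
   - Wittig methylenation (Ph3PCH3Br, KN(SiMe3)2, THF, −78 °C) should give 4.

3. Step 7. During cleavage and handling of the keto aldehyde, C3 may epimerise, or O1 (β to the new aldehyde) may be lost by β-elimination with opening of the oxolane. Selectivity between aldehyde and ketone may also be lost in step 8. The fallback removes the ketone before cleavage and restores it at the end; it sets out from 9 and comes back at 12.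
   - NaBH4 (MeOH, 0 °C) should reduce the ketone of 9 to [4-(benzyloxy)-3,5-dimethoxyphenyl][(3S,4S,5S)-5-[4-(benzyloxy)-3,5-dimethoxyphenyl]-4-ethenyloxolan-3-yl]methanol F9 (both carbinol epimers).
   - OsO4 (cat.)/NaIO4/2,6-lutidine in dioxane/H2O should take F9 through the triol 1-[(2S,3R,4S)-2-aryl-4-[aryl(hydroxy)methyl]oxolan-3-yl]ethane-1,2-diol F10 (not isolated; as SMILES below) to the hydroxy aldehyde (2S,3S,4S)-2-[4-(benzyloxy)-3,5-dimethoxyphenyl]-4-{[4-(benzyloxy)-3,5-dimethoxyphenyl](hydroxy)methyl}oxolane-3-carbaldehyde F11 (not isolated).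
   - NaBH4 added to the same flask should reduce F11 to the diol [4-(benzyloxy)-3,5-dimethoxyphenyl][(3S,4R,5S)-5-[4-(benzyloxy)-3,5-dimethoxyphenyl]-4-(hydroxymethyl)oxolan-3-yl]methanol F12.
   - Activated MnO2 (CH2Cl2, rt) should oxidise only the benzylic secondary alcohol of F12 and give 12.

**Further compounds**

F1 | step 6 | (S,E)-4-[4-(benzyloxy)-3,5-dimethoxyphenyl]-4-hydroxybut-2-en-1-yl acetate | CC(=O)OC/C=C/[C@H](O)c1cc(OC)c(OCc2ccccc2)c(OC)c1
F2 | step 6 | (S,E)-4-[4-(benzyloxy)-3,5-dimethoxyphenyl]-4-{3-[4-(benzyloxy)-3,5-dimethoxyphenyl]-3-oxopropoxy}but-2-en-1-yl acetate | CC(=O)OC/C=C/[C@H](OCCC(=O)c1cc(OC)c(OCc2ccccc2)c(OC)c1)c1cc(OC)c(OCc2ccccc2)c(OC)c1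
F3 | step 6 | lithium enolate of F2 (not isolated) | [Li+].CC(=O)OC/C=C/[C@H](OCC=C([O-])c1cc(OC)c(OCc2ccccc2)c(OC)c1)c1cc(OC)c(OCc2ccccc2)c(OC)c1
F4 | step 3 | ethyl (E)-3-[4-(benzyloxy)-3,5-dimethoxyphenyl]prop-2-enoate | CCOC(=O)/C=C/c1cc(OC)c(OCc2ccccc2)c(OC)c1
F5 | step 3 | (E)-3-[4-(benzyloxy)-3,5-dimethoxyphenyl]prop-2-enal (not isolated) | O=C/C=C/c1cc(OC)c(OCc2ccccc2)c(OC)c1
F6 | step 3 | (E)-3-[4-(benzyloxy)-3,5-dimethoxyphenyl]prop-2-en-1-ol | OC/C=C/c1cc(OC)c(OCc2ccccc2)c(OC)c1
F7 | step 3 | [(2R,3R)-3-[4-(benzyloxy)-3,5-dimethoxyphenyl]oxiran-2-yl]methanol | OC[C@H]1O[C@@H]1c1cc(OC)c(OCc2ccccc2)c(OC)c1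
F8 | step 3 | (2S,3R)-3-[4-(benzyloxy)-3,5-dimethoxyphenyl]oxirane-2-carbaldehyde | O=C[C@H]1O[C@@H]1c1cc(OC)c(OCc2ccccc2)c(OC)c1
F9 | step 7 | [4-(benzyloxy)-3,5-dimethoxyphenyl][(3S,4S,5S)-5-[4-(benzyloxy)-3,5-dimethoxyphenyl]-4-ethenyloxolan-3-yl]methanol (both carbinol epimers) | COc1cc(C(O)[C@@H]2CO[C@H](c3cc(OC)c(OCc4ccccc4)c(OC)c3)[C@H]2C=C)cc(OC)c1OCc1ccccc1
F10 | step 7 | 1-[(2S,3R,4S)-2-aryl-4-[aryl(hydroxy)methyl]oxolan-3-yl]ethane-1,2-diol, aryl = 4-(benzyloxy)-3,5-dimethoxyphenyl (triol, carbinol epimers, not isolated) | COc1cc(C(O)[C@@H]2CO[C@H](c3cc(OC)c(OCc4ccccc4)c(OC)c3)[C@H]2C(O)CO)cc(OC)c1OCc1ccccc1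
F11 | step 7 | (2S,3S,4S)-2-[4-(benzyloxy)-3,5-dimethoxyphenyl]-4-{[4-(benzyloxy)-3,5-dimethoxyphenyl](hydroxy)methyl}oxolane-3-carbaldehyde (carbinol epimers, not isolated) | COc1cc(C(O)[C@@H]2CO[C@H](c3cc(OC)c(OCc4ccccc4)c(OC)c3)[C@H]2C=O)cc(OC)c1OCc1ccccc1
F12 | step 7 | [4-(benzyloxy)-3,5-dimethoxyphenyl][(3S,4R,5S)-5-[4-(benzyloxy)-3,5-dimethoxyphenyl]-4-(hydroxymethyl)oxolan-3-yl]methanol (carbinol epimers) | COc1cc(C(O)[C@@H]2CO[C@H](c3cc(OC)c(OCc4ccccc4)c(OC)c3)[C@H]2CO)cc(OC)c1OCc1ccccc1
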